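**Retrosynthetic overview**

1. Core numbering: C1 (angelate carbinol), C2, C3 (senecioate carbinol), C4 (CMe2), C5, C6, C7 (ketone), C8=C9(CH3), C10, C11 (quaternary, CH3). The cyclobutane C5–C6–C11–C10 is bridged on one face by C7–C8–C9 and on the other by C1–C2–C3–C4. Read C5–C10–C9–C8–C7–C6–C11–C1–C2–C3–C4, the carbons form one unbranched farnesoate chain whose carboxyl carbon C5 faces C11 across the four-membered ring; the strategy rests on this.
2. Late disconnections: C1–O angelate, C7 oxygen (allylic oxidation), C3–O senecioate, C3 carbinol (from the ketone), C5–H (from a tertiary alcohol).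
3. C4–C5 (seven-membered ring): aldol of a C3=C4 samarium enolate onto the C5 cyclobutanone. A benzoyloxy group on C4 is added to the acyclic precursor so that SmI2 forms this enolate regiospecifically.
4. Key disconnection, C5–C6 and C10–C11: intramolecular vinylketene–alkene [2+2] of an acyclic (8R)-8-silyloxy-10-oxo-11-benzoyloxyfarnesoyl chloride, closing the cyclobutanone and the six-membered ring together.
5. Precursor: allyl geranate, SeO2 oxidation, boron aldol with 2-methyl-3-oxobutan-2-yl benzoate, Sharpless kinetic resolution (sets C1). Ring order: cyclobutanone plus six-membered ring (step 9), then seven-membered ring (step 11).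

Key step: step 9

Assumption: geranic acid is taken as the (2E) isomer; this geometry is erased when the vinylketene forms, so an E/Z mixture would serve as well.

Step 1
Reactants: 1 geranic acid; 2 allyl bromide
Product: 3 allyl geranate
Conditions: K2CO3, DMF, 25 °C
Reagents that add atoms: none
Why: SN2 O-alkylation of the carboxylate gives an ester that can later be cleaved without base, which a β-silyloxy ketone would not tolerate.

Step 2
Reactants: 3 allyl geranate
Product: 5 allyl (2E,6E)-3,7-dimethyl-8-oxoocta-2,6-dienoate, via allylic alcohol 4 (not isolated)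
Conditions: SeO2 (0.3 equiv), t-BuOOH, salicylic acid (cat.), CH2Cl2, 25 °C; then MnO2, CH2Cl2, 25 °C
Reagents that add atoms: tert-butyl hydroperoxide, CC(C)(C)OO
Why: SeO2/t-BuOOH allylic oxidation (ene reaction, then [2,3]-shift) attacks the (E)-methyl of the electron-rich terminal alkene and MnO2 takes the allylic alcohol to the enal, while the enoate and the allyl ester are deactivated.

Step 3
Reactants: 6 3-hydroxy-3-methylbutan-2-one; 7 benzoyl chloride
Product: 8 2-methyl-3-oxobutan-2-yl benzoate
Conditions: pyridine, DMAP (cat.), CH2Cl2, 40 °C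
Reagents that add atoms: none
Why: DMAP-catalysed acylation of the tertiary α-hydroxy ketone installs the benzoate that later leaves from C4 on reduction.

Step 4
Reactants: 8 2-methyl-3-oxobutan-2-yl benzoate; 5 allyl (2E,6E)-3,7-dimethyl-8-oxoocta-2,6-dienoate
Product: 10 racemic allyl (2E,6E)-11-benzoyloxy-8-hydroxy-3,7,11-trimethyl-10-oxododeca-2,6-dienoate, via boron enolate 9 (not isolated)
Conditions: (c-C6H11)2BCl, Et3N, Et2O, 0 °C; then 5, –78 to –20 °C; H2O2, MeOH, pH 7 buffer, 0 °C
Reagents that add atoms: none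
Why: Boron aldol reaction in which the ketone can enolise only at its methyl group and the dialkylboron enolate of an α-benzoyloxy ketone adds 1,2 to the enal, forming the C1 carbinol (chain C8) as a racemate.

Step 5
Reactants: 10 racemic aldol
Product: 11 (8R)-enantiomer of 10
Conditions: Ti(OiPr)4 (0.2 equiv), L-(+)-diisopropyl tartrate (0.24 equiv), t-BuOOH (0.6 equiv), 4 Å molecular sieves, CH2Cl2, –20 °C, stopped near 55 % conversion
Reagents that add atoms: none
Why: Sharpless kinetic resolution of a secondary allylic alcohol, in which L-(+)-tartrate epoxidises the (S)-enantiomer fast, so the (R)-alcohol should be recovered in high enantiomeric purity and C1 is set.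

Step 6
Reactants: 11 (8R)-alcohol
Product: 12 allyl (2E,6E,8R)-11-benzoyloxy-8-(tert-butyldimethylsilyloxy)-3,7,11-trimethyl-10-oxododeca-2,6-dienoate
Conditions: TBSOTf, 2,6-lutidine, CH2Cl2, –78 °C
Reagents that add atoms: tert-butyldimethylsilyl triflate, CC(C)(C)[Si](C)(C)OS(=O)(=O)C(F)(F)F
Why: Silyl triflate silylation at low temperature protects the carbinol without retro-aldol or enol silylation, and the bulky silyloxy group is the steric control element for step 9.

Step 7
Reactants: 12 silyl ether
Product: 13 (2E,6E,8R)-11-benzoyloxy-8-(tert-butyldimethylsilyloxy)-3,7,11-trimethyl-10-oxododeca-2,6-dienoic acid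
Conditions: Pd(PPh3)4 (5 mol %), morpholine, THF, 25 °C
Reagents that add atoms: none
Why: Tsuji–Trost deallylation (zerovalent palladium forms a π-allyl complex that morpholine captures) frees the acid under neutral conditions that spare the β-silyloxy ketone and the benzoate.

Step 8
Reactants: 13 acid
Product: 14 (2E,6E,8R)-11-benzoyloxy-8-(tert-butyldimethylsilyloxy)-3,7,11-trimethyl-10-oxododeca-2,6-dienoyl chloride (used crude)
Conditions: 1-chloro-N,N,2-trimethylprop-1-en-1-amine, CH2Cl2, 0 to 25 °C, evaporate
Reagents that add atoms: 1-chloro-N,N,2-trimethylprop-1-en-1-amine, CC(C)=C(Cl)N(C)C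
Why: Ghosez's α-chloroenamine gives the acid chloride without free HCl, so the allylic silyl ether survives.

Step 9
Reactants: 14 acid chloride
Product: 16 7-methyl-2-methylidenebicyclo[3.1.1]heptan-6-one bearing on C11 the (1R)-4-benzoyloxy-1-silyloxy-4-methyl-3-oxopentyl chain, via vinylketene 15 (not isolated)
Conditions: Et3N (5 equiv), toluene, 110 °C, 14 added over 8 h by syringe pump (final 0.005 M)
Reagents that add atoms: none
Why: Et3N removes HCl from 14 by γ-deprotonation at the C9 methyl to give vinylketene 15 (C5 ketene carbon, C10 α-carbon), which adds thermally across C6=C11 in an intramolecular ketene–alkene [2+2], C5 bonding to the less substituted C6 and C10 to C11, the carbon that carries the developing positive charge. The closest known reaction is the cyclisation of geranoyl and farnesoyl chlorides with Et3N to 2-methylenebicyclo[3.1.1]heptan-6-ones. The cyclobutanone (C5, C6, C11, C10) closes in the crossed mode forced by the three-atom tether C7–C8–C9, and the C5–C6 bond at the same time closes the six-membered ring C5–C10–C9–C8–C7–C6 in a 6-exo sense. Addition is suprafacial on the alkene, so the (E) geometry puts the C11 methyl cis to C7 (syn to the three-carbon bridge) and the side chain anti, while C6 and C10 follow from the bicyclic constraint. The step needs π-facial selectivity relative to the (R)-silyloxy centre at C1: the required addition is anti to the bulky silyloxy group in the rotamer that holds the C1 hydrogen next to the C11 methyl (A(1,2) strain) and C2 in the alkene plane, a bias that is not certain, but because 14 is a single enantiomer the other cycloadduct is a diastereomer and is removed by chromatography. It also needs γ-deprotonation at the methyl rather than at C8 and survival of the β-silyloxy ketone, both helped by slow addition at high dilution.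

Step 10
Reactants: 16 exocyclic alkene
Product: 17 2,7-dimethylbicyclo[3.1.1]hept-2-en-6-one analogue of 16 (C8=C9 endocyclic, same side chain)
Conditions: Pd/C (presaturated with H2, then Ar), EtOAc, 25 °C
Reagents that add atoms: none
Why: Palladium hydride alkene migration (the β-pinene to α-pinene type isomerisation, as used to reach chrysanthenone from its 2-methylene isomer) gives the trisubstituted C8=C9 alkene, the only alternative C9=C10 being a bridgehead alkene.

Step 11
Reactants: 17 benzoyloxy ketone
Product: 19 tricyclic β-hydroxy ketone with C1 silyloxy and C3 ketone and tertiary C5 hydroxyl, via samarium enolate 18 (not isolated)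
Conditions: SmI2 (2.2 equiv, added dropwise), THF, –78 to –20 °C; aq. NH4Cl
Reagents that add atoms: none
Why: SmI2 reductively cleaves the α-benzoyloxy ketone to a trivalent samarium enolate fixed at C3=C4, which adds to the strained cyclobutanone in a Reformatsky-type intramolecular aldol closing the seven-membered ring; the tether reaches C5 only from the face anti to the C7–C9 bridge, so the C5 hydroxyl ends up syn to that bridge.

Step 12
Reactants: 19 tricyclic β-hydroxy ketone
Product: 22 tricyclic ketone with C5–H and C1 silyloxy and C3 ketone, via chlorooxalate 20 (not isolated), via oxalate thiohydroxamate 21 (not isolated)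
Conditions: (COCl)2, 2,6-lutidine, CH2Cl2, 0 °C, evaporate; then N-hydroxypyridine-2-thione sodium salt (C5H4NNaOS), DMAP (cat.), t-BuSH, toluene, 80 °C
Reagents that add atoms: none
Why: Barton–Crich deoxygenation of a tertiary alcohol, in which the mixed oxalate thiohydroxamate fragments in a thiyl radical chain with loss of two CO2 to the tertiary C5 radical that takes hydrogen from the thiol faster than a cyclobutyl radical can open; C4 must stay anti to the C7–C9 bridge, so only one configuration at C5 is possible.

Step 13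
Reactants: 22 tricyclic ketone
Product: 23 (1R,3R)-1-silyloxy-3-hydroxy tricycle
Conditions: NaBH4, MeOH/THF, –20 to 0 °C
Reagents that add atoms: none
Why: Hydride reduction under substrate control: the seven-membered ring should adopt the twist form with the C1 silyloxy group pseudo-equatorial and its dipole away from the carbonyl, the face towards the cyclobutane is blocked by C10–H, and attack from the open face gives the 1,3-anti (3R) alcohol, as in the polar model for β-silyloxy ketones.

Step 14
Reactants: 23 alcohol; 24 3-methylbut-2-enoyl chloride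
Product: 25 (1R,3R)-1-silyloxy-3-senecioyloxy tricycle
Conditions: pyridine, DMAP, CH2Cl2, 40 °C
Reagents that add atoms: none
Why: DMAP-catalysed acylation of the only free hydroxyl, with pyridine as base because stronger amines deconjugate the acid chloride through its vinylketene.

Step 15
Reactants: 25 senecioate
Product: 26 C7 enone (C7=O, C8=C9)
Conditions: CrO3, 3,5-dimethylpyrazole, CH2Cl2, –20 °C
Reagents that add atoms: chromium trioxide, O=[Cr](=O)=O
Why: Allylic oxidation with the CrO3–dimethylpyrazole complex, as in α-pinene to verbenone: C7 is the only secondary allylic position of the electron-rich ring alkene, the allylic bridgehead C10–H cannot form a planar allyl system, and the electron-poor senecioate alkene reacts far more slowly.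

Step 16
Reactants: 26 silyl ether
Product: 27 (1R)-alcohol
Conditions: HF·pyridine, THF, 0 to 25 °C
Reagents that add atoms: none
Why: Fluoride cleavage of the silyl ether under buffered acidic conditions avoids a free alkoxide next to the C3 ester (acyl migration) and leaves the enone and ester intact.

Step 17
Reactants: 27 alcohol; 28 angelic acid
Product: 29 target
Conditions: 2,4,6-trichlorobenzoyl chloride, Et3N, toluene, 25 °C; then 27, toluene, 80 °C
Reagents that add atoms: none
Why: Yamaguchi-type mixed anhydride esterification without DMAP, the conditions that transfer the angeloyl group to hindered alcohols without (Z) to (E) isomerisation to the tiglate.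

**Compound list**

1 | geranic acid, (2E)-3,7-dimethylocta-2,6-dienoic acid | CC(C)=CCC/C(C)=C/C(=O)O | starting material
2 | allyl bromide | C=CCBr | starting material
3 | allyl (2E)-3,7-dimethylocta-2,6-dienoate | CC(C)=CCC/C(C)=C/C(=O)OCC=C | intermediate
4 | allyl (2E,6E)-8-hydroxy-3,7-dimethylocta-2,6-dienoate | OC/C(C)=C/CC/C(C)=C/C(=O)OCC=C | intermediate
5 | allyl (2E,6E)-3,7-dimethyl-8-oxoocta-2,6-dienoate | O=C/C(C)=C/CC/C(C)=C/C(=O)OCC=C | intermediate
6 | 3-hydroxy-3-methylbutan-2-one | CC(=O)C(C)(C)O | starting material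
7 | benzoyl chloride | O=C(Cl)c1ccccc1 | starting material
8 | 2-methyl-3-oxobutan-2-yl benzoate | CC(=O)C(C)(C)OC(=O)c1ccccc1 | intermediate
9 | dicyclohexylboron enolate of 8 | C=C(OB(C1CCCCC1)C1CCCCC1)C(C)(C)OC(=O)c1ccccc1 | intermediate
10 | racemic allyl (2E,6E)-11-benzoyloxy-8-hydroxy-3,7,11-trimethyl-10-oxododeca-2,6-dienoate | CC(C)(OC(=O)c1ccccc1)C(=O)CC(O)/C(C)=C/CC/C(C)=C/C(=O)OCC=C | intermediate
11 | (8R)-enantiomer of 10 | CC(C)(OC(=O)c1ccccc1)C(=O)C[C@@H](O)/C(C)=C/CC/C(C)=C/C(=O)OCC=C | intermediate
12 | (8R)-tert-butyldimethylsilyl ether of 11 | CC(C)(OC(=O)c1ccccc1)C(=O)C[C@@H](O[Si](C)(C)C(C)(C)C)/C(C)=C/CC/C(C)=C/C(=O)OCC=C | intermediate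
13 | carboxylic acid from 12 | CC(C)(OC(=O)c1ccccc1)C(=O)C[C@@H](O[Si](C)(C)C(C)(C)C)/C(C)=C/CC/C(C)=C/C(=O)O | intermediate
14 | acid chloride from 13 (key-step precursor) | CC(C)(OC(=O)c1ccccc1)C(=O)C[C@@H](O[Si](C)(C)C(C)(C)C)/C(C)=C/CC/C(C)=C/C(Cl)=O | intermediate
15 | vinylketene (C5=C10 ketene, C9 methylidene) | CC(C)(OC(=O)c1ccccc1)C(=O)C[C@@H](O[Si](C)(C)C(C)(C)C)/C(C)=C/CCC(=C)C=C=O | intermediate
16 | cycloadduct: 7-methyl-2-methylidenebicyclo[3.1.1]heptan-6-one, C11 methyl syn to the three-carbon bridge, (1R) side chain anti | CC(C)(OC(=O)c1ccccc1)C(=O)C[C@@H](O[Si](C)(C)C(C)(C)C)[C@@]1(C)[C@@H]2CCC(=C)[C@H]1C2=O | intermediate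
17 | endocyclic isomer of 16 (C8=C9) | CC(C)(OC(=O)c1ccccc1)C(=O)C[C@@H](O[Si](C)(C)C(C)(C)C)[C@@]1(C)[C@@H]2CC=C(C)[C@H]1C2=O | intermediate
18 | diiodosamarium enolate (C3=C4) | I[Sm](OC(=C(C)C)C[C@@H](O[Si](C)(C)C(C)(C)C)[C@@]1(C)[C@@H]2CC=C(C)[C@H]1C2=O)I | intermediate
19 | tricyclic β-hydroxy ketone: C1 silyloxy, C3 ketone, C5 hydroxyl syn to the C7–C9 bridge | CC(C)(C)[Si](C)(C)O[C@@H]1CC(=O)C(C)(C)[C@]2(O)[C@H]3CC=C(C)[C@@H]2[C@]31C | intermediate
20 | C5 chlorooxalate of 19 | CC(C)(C)[Si](C)(C)O[C@@H]1CC(=O)C(C)(C)[C@]2(OC(=O)C(Cl)=O)[C@H]3CC=C(C)[C@@H]2[C@]31C | intermediate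
21 | C5 oxalate ester of N-hydroxypyridine-2-thione | CC(C)(C)[Si](C)(C)O[C@@H]1CC(=O)C(C)(C)[C@]2(OC(=O)C(=O)ON4C=CC=CC4=S)[C@H]3CC=C(C)[C@@H]2[C@]31C | intermediate
22 | tricyclic ketone: C1 silyloxy, C3 ketone, C5–H | CC(C)(C)[Si](C)(C)O[C@@H]1CC(=O)C(C)(C)[C@@H]2[C@H]3CC=C(C)[C@@H]2[C@]31C | intermediate
23 | (1R,3R)-1-silyloxy-3-hydroxy tricycle | CC(C)(C)[Si](C)(C)O[C@@H]1C[C@@H](O)C(C)(C)[C@@H]2[C@H]3CC=C(C)[C@@H]2[C@]31C | intermediate
24 | 3-methylbut-2-enoyl chloride | CC(C)=CC(Cl)=O | starting material
25 | (1R,3R)-1-silyloxy-3-senecioyloxy tricycle | CC(C)(C)[Si](C)(C)O[C@@H]1C[C@@H](OC(=O)C=C(C)C)C(C)(C)[C@@H]2[C@H]3CC=C(C)[C@@H]2[C@]31C | intermediate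
26 | C7 enone of 25 | CC(C)(C)[Si](C)(C)O[C@@H]1C[C@@H](OC(=O)C=C(C)C)C(C)(C)[C@@H]2[C@H]3C(=O)C=C(C)[C@@H]2[C@]31C | intermediate
27 | (1R)-alcohol from 26 | O[C@@H]1C[C@@H](OC(=O)C=C(C)C)C(C)(C)[C@@H]2[C@H]3C(=O)C=C(C)[C@@H]2[C@]31C | intermediate
28 | angelic acid, (Z)-2-methylbut-2-enoic acid | C/C=C(/C)C(=O)O | starting material
29 | target CNP0277258.2 | C/C=C(/C)C(=O)O[C@@H]1C[C@@H](OC(=O)C=C(C)C)C(C)(C)[C@@H]2[C@H]3C(=O)C=C(C)[C@@H]2[C@]31C | target

**Step count and risks**

Total steps: 17. Longest linear sequence: 16 (steps 1, 2 and 4–17 from geranic acid).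

Steps most likely to fail:

1. Step 9. Process: weak or reversed π-facial induction by the C1 silyloxy centre. A transition state with the C1–O bond in the alkene plane and C2 anti to the ketene would give the cycloadduct with the mirror-image ring system. If the induction is only weak, 16 is separated from its diastereomer. If it is reversed, the fallback uses the other enantiomer of the alcohol and corrects C1 by redox afterwards; it sets out from 10 and comes back at 23. Resolution of 10 with D-(–)-diisopropyl tartrate leaves the (8S)-alcohol F1. The operations of steps 6 to 8 give the silyl ether F2, the acid F3 and the acid chloride F4. The cycloaddition of step 9 should then give the C1 epimer of 16 with the required ring system, cyclobutanone F5. Steps 10 to 12 take it to the endocyclic alkene F6, the tricyclic hydroxy ketone F7 and the C1 epimer of 22, ketone F8. HF·pyridine gives the (1S)-hydroxy ketone F9. Chelation-controlled syn reduction (Et2BOMe, NaBH4, THF/MeOH, –78 °C, Narasaka–Prasad) sets C3 as in the target and gives the syn diol F10. TEMPO/PhI(OAc)2 should oxidise the less hindered C1 carbinol (its quaternary neighbour has two ring bonds tied back, whereas C3 lies next to the gem-dimethyl carbon) to the C1 ketone F11. Hydroxyl-directed anti reduction from the C3 hydroxyl (Me4NBH(OAc)3, MeCN/AcOH, –30 °C, Evans–Saksena) gives the (1R,3R)-diol F12. TBSOTf (1 equiv) with 2,6-lutidine at –78 °C silylates the same less hindered C1 hydroxyl and returns 23.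

2. Step 11. Process: protonation of the samarium enolate, or reduction of the cyclobutanone, competing with bond formation between two fully substituted carbons. The fallback separates enolate formation from the aldol; it sets out from 17 and comes back at 19. SmI2 at –78 °C followed by Me3SiCl/Et3N traps the regiodefined enolate as the trimethylsilyl enol ether F13. TiCl4 in CH2Cl2 at –78 °C then effects an intramolecular Mukaiyama aldol onto the cyclobutanone, and aqueous work-up gives 19.

3. Step 12. Process: failure to acylate the very hindered tertiary C5 hydroxyl, or capture of the alkoxycarbonyl radical before it loses the second CO2. The fallback is a Barton–McCombie deoxygenation after the C3 ketone is taken out of play; it sets out from 19 and comes back at 23. NaBH4 reduces C3 (same facial argument as step 13) to the diol F14. TESOTf (1.1 equiv) with 2,6-lutidine at –78 °C protects only the secondary hydroxyl, giving the triethylsilyl ether F15. KN(SiMe3)2 and CS2, then MeI, give the tertiary S-methyl xanthate F16, which cannot undergo Chugaev elimination because both neighbours are bridgeheads. Bu3SnH/AIBN in toluene at 80 °C gives the deoxygenated bis-silyl ether F17. PPTS in MeOH removes the triethylsilyl group selectively and returns 23.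

**Further compounds**

F1 | step 9 | (8S)-enantiomer of 10 | CC(C)(OC(=O)c1ccccc1)C(=O)C[C@H](O)/C(C)=C/CC/C(C)=C/C(=O)OCC=C
F2 | step 9 | (8S)-tert-butyldimethylsilyl ether | CC(C)(OC(=O)c1ccccc1)C(=O)C[C@H](O[Si](C)(C)C(C)(C)C)/C(C)=C/CC/C(C)=C/C(=O)OCC=C
F3 | step 9 | (8S)-acid | CC(C)(OC(=O)c1ccccc1)C(=O)C[C@H](O[Si](C)(C)C(C)(C)C)/C(C)=C/CC/C(C)=C/C(=O)O
F4 | step 9 | (8S)-acid chloride | CC(C)(OC(=O)c1ccccc1)C(=O)C[C@H](O[Si](C)(C)C(C)(C)C)/C(C)=C/CC/C(C)=C/C(Cl)=O
F5 | step 9 | C1 epimer of 16 | CC(C)(OC(=O)c1ccccc1)C(=O)C[C@H](O[Si](C)(C)C(C)(C)C)[C@@]1(C)[C@@H]2CCC(=C)[C@H]1C2=O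
F6 | step 9 | C1 epimer of 17 | CC(C)(OC(=O)c1ccccc1)C(=O)C[C@H](O[Si](C)(C)C(C)(C)C)[C@@]1(C)[C@@H]2CC=C(C)[C@H]1C2=O
F7 | step 9 | C1 epimer of 19 | CC(C)(C)[Si](C)(C)O[C@H]1CC(=O)C(C)(C)[C@]2(O)[C@H]3CC=C(C)[C@@H]2[C@]31C
F8 | step 9 | C1 epimer of 22 | CC(C)(C)[Si](C)(C)O[C@H]1CC(=O)C(C)(C)[C@@H]2[C@H]3CC=C(C)[C@@H]2[C@]31C
F9 | step 9 | (1S)-1-hydroxy-3-oxo tricycle | O[C@H]1CC(=O)C(C)(C)[C@@H]2[C@H]3CC=C(C)[C@@H]2[C@]31C
F10 | step 9 | (1S,3R)-syn diol | O[C@H]1C[C@@H](O)C(C)(C)[C@@H]2[C@H]3CC=C(C)[C@@H]2[C@]31C
F11 | step 9 | (3R)-3-hydroxy-1-oxo tricycle | O=C1C[C@@H](O)C(C)(C)[C@@H]2[C@H]3CC=C(C)[C@@H]2[C@]31C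
F12 | step 9 | (1R,3R)-diol | O[C@@H]1C[C@@H](O)C(C)(C)[C@@H]2[C@H]3CC=C(C)[C@@H]2[C@]31C
F13 | step 11 | trimethylsilyl enol ether (C3=C4) of the debenzoyloxylated ketone | CC(C)=C(O[Si](C)(C)C)C[C@@H](O[Si](C)(C)C(C)(C)C)[C@@]1(C)[C@@H]2CC=C(C)[C@H]1C2=O
F14 | step 12 | (1R,3R)-1-silyloxy-3,5-diol | CC(C)(C)[Si](C)(C)O[C@@H]1C[C@@H](O)C(C)(C)[C@]2(O)[C@H]3CC=C(C)[C@@H]2[C@]31C
F15 | step 12 | 3-triethylsilyl ether of F14 | CC(C)(C)[Si](C)(C)O[C@@H]1C[C@@H](O[Si](CC)(CC)CC)C(C)(C)[C@]2(O)[C@H]3CC=C(C)[C@@H]2[C@]31C
F16 | step 12 | C5 S-methyl xanthate of F15 | CC(C)(C)[Si](C)(C)O[C@@H]1C[C@@H](O[Si](CC)(CC)CC)C(C)(C)[C@]2(OC(=S)SC)[C@H]3CC=C(C)[C@@H]2[C@]31C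
F17 | step 12 | deoxygenated bis-silyl ether | CC(C)(C)[Si](C)(C)O[C@@H]1C[C@@H](O[Si](CC)(CC)CC)C(C)(C)[C@@H]2[C@H]3CC=C(C)[C@@H]2[C@]31C
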